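# Proposed synthesis of (−)-thujaplicatin (22)

## The problem

(−)-Thujaplicatin (22) is a single γ-butyrolactone (O1, carbonyl C2, C3, C4, methylene C5) with no ring fusion. C3 carries a 3,4-dihydroxy-5-methoxybenzyl arm and C4 a 4-hydroxy-3-methoxybenzyl arm, trans to each other and both R. The two aryl groups differ by one oxygen substituent, so the arms cannot come from a symmetrical dimerisation and must be attached in two separate, regiodefined bond formations. Only C4 has to be set absolutely: C3 lies α to the carbonyl, can be enolised and settles trans to the C4 arm at equilibrium, so C4 controls C3. The lactone of 22 has nothing next to C4 that distinguishes its two faces, so the absolute control must come from a catalyst or from a temporary stereocentre. The three phenols, two of them an air-sensitive catechol, must be masked against bases, organometallic reagents and photooxidants and released last under neutral, non-oxidising conditions. The lactone opens with hydroxide and epimerises at C3 with base. The enabling feature is twofold. The bond from C4 to its benzylic CH2 lies β to the C2 carbonyl, so a benzyl radical can form it by adding to a C3=C4 double bond. C5, a plain OCH2 in 22, can be carried one oxidation level higher as a mixed acetal with a chiral alcohol, which puts a removable stereocentre on the ring atom next to C4.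

## Retrosynthesis

22 to 21. The three phenolic O–H bonds are traced back to O-benzyl ethers. Silyl ethers would be lost in aqueous hydroxide and extra methyl ethers could not be told apart from the two native ones. Benzyl ethers should pass zinc, palladium, photoredox, amidine base and hydroxide, and leave by neutral hydrogenolysis, which suits the sensitive catechol. The forward step only has to spare the lactone and the benzylic C–C bonds.

21 to 18. The C5 methylene of 21 is traced back to an acetal carbon bearing the (1R,2S,5R)-menthyloxy group. An auxiliary on the acyl side would need cleavage and a separate lactonisation. The acetal auxiliary sits in the ring beside C4, comes from cheap 4 and is released as 4 again. The forward reaction is one flask: opening of the acyl acetal, reduction of aldehyde 19 to hydroxy acid 20, and relactonisation. It must not disturb C3 or C4.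

18 to 14 and 16 (key disconnection). The C4–CH2 bond is cut, giving the 3-substituted 5-menthyloxybutenolide 14 and a 4-benzyloxy-3-methoxybenzyl radical, for which arylacetic acid 16 is the precursor after loss of CO2. Cutting the C3–CH2 bond instead (enolate alkylation) would leave the C4 problem unsolved. An anionic benzyl donor would need an umpolung reagent and a desulfurisation, and basic organometallics would deprotonate C5 of 14. The neutral, nucleophilic radical matches the electron-poor β-carbon. The cut divides the molecule into two halves of similar size and removes two stereocentres. The forward step must add at C4 only and trans to the menthyloxy group, keep C5 intact until then, and bring the kinetic C3 epimer 17 to 18.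

14 to 8 and 12. The sp2–sp3 bond between C3 and its benzylic CH2 is cut, giving bromobutenolide 8 and benzyl chloride 12, joined through benzylzinc chloride 13. Against an aldol–dehydration–deoxygenation sequence this is one step, non-basic and leaves the C5 acetal alone. The forward reaction is a Negishi coupling of a vinylic bromide.

8 to 6, and 6 to 3 and 4, and 3 to 1. The C3–Br bond is removed, then the acetal C5–O bond is cut to give pseudo-acid 3 and menthol 4. The epimers 5 and 6 interconvert under acid and 6 crystallises, so the stereocentre costs no chromatography. 3 comes from furfural 1 by oxidative excision of the formyl carbon through endoperoxide 2.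

12 to 11 to 10 to 9, and 16 to 15. Chloride 12 goes back through alcohol 11 and aldehyde 10 to 5-hydroxyvanillin 9 by functional-group changes. Acid 16 is the O-benzyl ether of homovanillic acid 15.

## Roads not taken

Alternative 1: The carbonyl carbon is taken out as carbon monoxide by cutting C2–C3 and C2–O1, leading back to homopropargylic alcohol A1. In the forward step Pd(OAc)2, 1,4-bis(diphenylphosphino)butane and p-toluenesulfonic acid under CO would add H and the acyl group syn across the alkyne and close the five-membered ring to the (E)-arylidene lactone A2.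
- Merits: ring and carbonyl form in one step, and the C4 centre of A1 and A2 is not epimerisable. A final hydrogenation could in principle reduce the exocyclic alkene and remove the benzyl ethers together, which would be shorter after the key step than the chosen plan.
- Weak points: the key step sets no stereocentre, so C4 must be built into A1 by separate asymmetric chemistry plus alkyne construction. Hydropalladation of an internal aryl alkyne can place palladium on either carbon, which opens the way to a six-membered unsaturated lactone. Pressurised CO is needed. Hydrogen would add to A2 from the face away from the C4 arm and give the 3,4-cis lactone, and correcting this with base on a free catechol is unattractive, so reduction and deprotection would have to be separated again.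
- Comparison: the chosen plan sets C4 in the bond-forming step and equilibrates C3 while all phenols are still protected.

Alternative 2: The C4–C5 bond is cut, leading back to stannylmethyl ether A3 of an (S,Z)-allylic benzylic alcohol. Tin–lithium exchange with n-BuLi at −78 °C would trigger the [2,3] shift to homoallylic alcohol A4 with an (E)-styrene.
- Merits: chirality transfer from a Z-allylic ether through an ordered sigmatropic transition state is very reliable. In stereochemical certainty at C4 this step is at least as good as the radical addition, and no auxiliary remains on the skeleton.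
- Weak points: A3 needs an enantiopure Z-allylic alcohol and stoichiometric tin. Its carbinol carbon is benzylic and electron-rich, so the [1,2] shift and ionisation compete. Above all, A4 lacks the carbonyl carbon C2: the styrene would have to be carbonylated at the carbon remote from the aryl ring, against the benzylic position and a six-membered lactone, and C3 would again be set only afterwards.
- Comparison: the route would be several steps longer. Against the cleaner stereochemical step the chosen plan sets a key step that joins the two halves and delivers the full skeleton two steps from the target.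

Alternative 3: The aryl–CH2 bond of the C3 arm is cut, leading back to the (R)-α-methylene lactone A5 and arylboronic acid A6. [RhCl(C8H12)]2 and KOH in aqueous dioxane would transfer the aryl group to the exocyclic CH2 and protonate the rhodium enolate to give A7, which is the same compound as 21.
- Merits: conjugate arylation of α-methylene carbonyl compounds is a well-behaved two-electron process with no radical dimerisation, and it ends at 21 without an auxiliary to remove. In the certainty of the key step this road is better than the chosen one.
- Weak points: the step creates no absolute stereochemistry, so A5 must already be enantiopure, which needs an asymmetric catalyst or a resolution plus an α-methylenation. C3 is again set by protonation and would need the same equilibration. Hot aqueous KOH can open the lactone and protodeboronate the electron-rich A6, and β-hydride elimination would lead to the arylidene lactone A2.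
- Comparison: the step counts are similar. Against its riskier key step the chosen plan sets absolute configuration from a cheap, recoverable auxiliary purified by crystallisation, and C–C bond formation and C4 control in one operation. If the radical addition proves too sluggish, this is the strongest reserve.

Key step: step 9

Assumption: kinetic protonation of the C3 enolate in step 9 is taken to favour the 3,4-cis lactone 17, so the route equilibrates C3 with DBU in the same flask and does not depend on the kinetic outcome.

## Route

Menthyloxy means (1R,2S,5R)-2-isopropyl-5-methylcyclohexyloxy throughout.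

Step 1
Reactants: 1 furfural
Product: 3 5-hydroxyfuran-2(5H)-one (racemic), via furfural endoperoxide 2 (not isolated)
Conditions: O2, rose bengal (cat.), MeOH, visible light, 20 °C
Reagents that add atoms: dioxygen, O=O
Why: Dye-sensitised photooxygenation: singlet oxygen adds [4+2] across C2 and C5 of the furan to give 2, methanol adds to the formyl group and the adduct fragments with loss of methyl formate, leaving the lactone carbonyl and the C5 hydroxyl, both from O2.

Step 2
Reactants: 3 5-hydroxyfuran-2(5H)-one; 4 (−)-menthol
Product: 6 (5R)-5-[(1R,2S,5R)-menthyloxy]furan-2(5H)-one, via (5S)-acetal epimer 5 (not isolated)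
Conditions: CSA (cat.), toluene, reflux, Dean–Stark; crystallisation from petroleum ether, mother liquor re-equilibrated with CSA and crystallised again
Reagents that add atoms: none
Why: Acid-catalysed acetalisation of the pseudo-acid gives both C5 epimers, which interconvert under acid; the (5R)-epimer is the crystalline one, so C5 is set by crystallisation with recycling of 5.

Step 3
Reactants: 6 (5R)-5-menthyloxyfuran-2(5H)-one
Product: 8 (5R)-3-bromo-5-[(1R,2S,5R)-menthyloxy]furan-2(5H)-one, via 3,4-dibromo lactone 7 (not isolated)
Conditions: Br2, CH2Cl2, 0 °C; then Et3N, 0 °C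
Reagents that add atoms: bromine, BrBr
Why: Anti addition of bromine to the enoate and E1cB dehydrobromination (the C3 proton is the acidic one, the C4 bromide leaves) give the α-bromobutenolide; C5 is not involved and short exposure to the amine at 0 °C should leave the acetal configuration intact.

Step 4
Reactants: 9 5-hydroxyvanillin (3,4-dihydroxy-5-methoxybenzaldehyde)
Product: 10 3,4-bis(benzyloxy)-5-methoxybenzaldehyde
Conditions: BnBr, K2CO3, DMF, 60 °C
Reagents that add atoms: benzyl bromide, BrCc1ccccc1
Why: Williamson etherification of both phenoxides; the aldehyde is inert to carbonate.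

Step 5
Reactants: 10 3,4-bis(benzyloxy)-5-methoxybenzaldehyde
Product: 11 [3,4-bis(benzyloxy)-5-methoxyphenyl]methanol
Conditions: NaBH4, MeOH–THF, 0 °C
Reagents that add atoms: none
Why: Borohydride reduction of an aromatic aldehyde; benzyl ethers are untouched.

Step 6
Reactants: 11 [3,4-bis(benzyloxy)-5-methoxyphenyl]methanol
Product: 12 3,4-bis(benzyloxy)-5-methoxybenzyl chloride
Conditions: SOCl2, DMF (cat.), CH2Cl2, 0 °C
Reagents that add atoms: thionyl chloride, O=S(Cl)Cl
Why: Chlorodehydroxylation through the chlorosulfite; the electron-rich benzylic position reacts quickly at 0 °C and the chloride is the preferred partner for zinc insertion.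

Step 7
Reactants: 12 3,4-bis(benzyloxy)-5-methoxybenzyl chloride; 8 (5R)-3-bromo-5-menthyloxyfuran-2(5H)-one
Product: 14 (5R)-3-[3,4-bis(benzyloxy)-5-methoxybenzyl]-5-[(1R,2S,5R)-menthyloxy]furan-2(5H)-one, via benzylzinc chloride 13 (not isolated)
Conditions: 12, Zn dust, LiCl, THF, 25 °C; then 8, Pd(PPh3)4 (5 mol%), THF, 25 to 50 °C
Reagents that add atoms: none
Why: LiCl-promoted zinc insertion into the benzylic C–Cl bond gives 13; Negishi coupling (oxidative addition of zerovalent palladium into the C3–Br bond, transmetallation, reductive elimination) forms the C3–CH2 bond, and the neutral organozinc should neither add to the butenolide nor deprotonate C5.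

Step 8
Reactants: 15 homovanillic acid
Product: 16 2-(4-benzyloxy-3-methoxyphenyl)acetic acid
Conditions: BnBr, NaOH, EtOH–H2O, reflux; then HCl
Reagents that add atoms: benzyl bromide, BrCc1ccccc1
Why: Williamson etherification of the phenoxide of the dianion; any benzyl ester formed is saponified in the same alkaline medium, so acidification should return only the O-benzyl acid.

Step 9
Reactants: 14 (5R)-3-[3,4-bis(benzyloxy)-5-methoxybenzyl]-5-menthyloxyfuran-2(5H)-one; 16 2-(4-benzyloxy-3-methoxyphenyl)acetic acid
Product: 18 (3R,4R,5R)-3-[3,4-bis(benzyloxy)-5-methoxybenzyl]-4-(4-benzyloxy-3-methoxybenzyl)-5-[(1R,2S,5R)-menthyloxy]dihydrofuran-2(3H)-one, via 3,4-cis lactone 17 (not isolated)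
Conditions: 16 (2.5 equiv), 4CzIPN (3 mol%), Cs2CO3 (10 mol%), degassed DMF, 450 nm LEDs, 25 °C; then DBU (3 equiv), 60 °C
Reagents that add atoms: none
Why: Photoexcited 4CzIPN oxidises the cesium carboxylate of 16, CO2 is lost and the electron-rich benzyl radical adds to the unsubstituted β-carbon C4 of the electron-poor butenolide 14; the tertiary α-acyl radical at C3 is reduced by the catalyst radical anion to the lactone enolate, which is protonated by free 16 and so regenerates the carboxylate. The closest known reaction type is the photoredox decarboxylative Giese addition of arylacetic acids to enoate acceptors, together with the anti-selective addition of carbon radicals to 5-alkoxybutenolides, including ones that carry an α-substituent. No ring is closed. C4 is controlled by the C5 acetal: the menthyloxy group covers one face of the planar butenolide and the radical enters trans to it, which with the (5R)-acetal gives (4R). C3 is not controlled kinetically, because protonation from the side away from the new C4 arm gives the 3,4-cis lactone 17; it is set thermodynamically when DBU enolises C3 reversibly and the all-trans lactone 18 should dominate at equilibrium. The step needs attack at C4 only (polarity matching and the stabilised tertiary radical that results), face selectivity (the acetal) and an intact C5 configuration before addition, which is why carbonate is kept catalytic and free acid is always present, so that no base able to form the 2-oxidofuran from 14 is in the flask. An excess of 16 and a low photon flux should keep the benzyl radical concentration low and limit its dimerisation.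

Step 10
Reactants: 18 (3R,4R,5R)-3-[3,4-bis(benzyloxy)-5-methoxybenzyl]-4-(4-benzyloxy-3-methoxybenzyl)-5-menthyloxydihydrofuran-2(3H)-one
Product: 21 (3R,4R)-3-[3,4-bis(benzyloxy)-5-methoxybenzyl]-4-(4-benzyloxy-3-methoxybenzyl)dihydrofuran-2(3H)-one, via formyl acid 19 (not isolated), via hydroxy acid 20 (not isolated)
Conditions: NaBH4, KOH, EtOH–H2O, 0 to 25 °C; then 2 M HCl, 25 °C
Reagents that add atoms: potassium hydroxide, [K+].[OH-] (its oxygen enters the carboxylate of 19 and is retained statistically as the lactone carbonyl oxygen)
Why: Hydroxide opens the acyl acetal at C2, the hemiacetal collapses to aldehyde 19 with release of menthol, borohydride reduces the aldehyde at once to 20, and acidification closes the γ-lactone; C3 sits α to a carboxylate and C4 α to an aldehyde that should be reduced faster than it enolises, so both centres should be retained.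

Step 11
Reactants: 21 (3R,4R)-3-[3,4-bis(benzyloxy)-5-methoxybenzyl]-4-(4-benzyloxy-3-methoxybenzyl)dihydrofuran-2(3H)-one
Product: 22 (−)-thujaplicatin, (3R,4R)-3-(3,4-dihydroxy-5-methoxybenzyl)-4-(4-hydroxy-3-methoxybenzyl)dihydrofuran-2(3H)-one
Conditions: H2 (1 atm), 10% Pd/C, EtOAc–MeOH, 25 °C
Reagents that add atoms: none
Why: Hydrogenolysis of three aryl benzyl ethers under neutral conditions; the lactone, the aryl methyl ethers and both stereocentres are not affected, and the catechol is kept under inert gas during work-up.

## Compound list

1 | furfural (furan-2-carbaldehyde) | O=Cc1ccco1 | starting material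
2 | furfural endoperoxide (2,3,7-trioxabicyclo[2.2.1]hept-5-ene-1-carbaldehyde, racemic) | O=CC12OOC(C=C1)O2 | intermediate
3 | 5-hydroxyfuran-2(5H)-one (racemic) | O=C1C=CC(O)O1 | intermediate
4 | (−)-menthol, (1R,2S,5R)-2-isopropyl-5-methylcyclohexan-1-ol | CC(C)[C@@H]1CC[C@@H](C)C[C@H]1O | starting material
5 | (5S)-5-[(1R,2S,5R)-menthyloxy]furan-2(5H)-one | O=C1C=C[C@@H](O[C@@H]2C[C@H](C)CC[C@H]2C(C)C)O1 | intermediate
6 | (5R)-5-[(1R,2S,5R)-menthyloxy]furan-2(5H)-one | O=C1C=C[C@H](O[C@@H]2C[C@H](C)CC[C@H]2C(C)C)O1 | intermediate
7 | (5R)-3,4-dibromo-5-[(1R,2S,5R)-menthyloxy]dihydrofuran-2(3H)-one (3,4-trans; C3 and C4 not assigned, both are erased in the elimination) | O=C1C(Br)C(Br)[C@H](O[C@@H]2C[C@H](C)CC[C@H]2C(C)C)O1 | intermediate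
8 | (5R)-3-bromo-5-[(1R,2S,5R)-menthyloxy]furan-2(5H)-one | O=C1C(Br)=C[C@H](O[C@@H]2C[C@H](C)CC[C@H]2C(C)C)O1 | intermediate
9 | 5-hydroxyvanillin (3,4-dihydroxy-5-methoxybenzaldehyde) | COc1cc(C=O)cc(O)c1O | starting material
10 | 3,4-bis(benzyloxy)-5-methoxybenzaldehyde | COc1cc(C=O)cc(OCc2ccccc2)c1OCc1ccccc1 | intermediate
11 | [3,4-bis(benzyloxy)-5-methoxyphenyl]methanol | COc1cc(CO)cc(OCc2ccccc2)c1OCc1ccccc1 | intermediate
12 | 3,4-bis(benzyloxy)-5-methoxybenzyl chloride | COc1cc(CCl)cc(OCc2ccccc2)c1OCc1ccccc1 | intermediate
13 | [3,4-bis(benzyloxy)-5-methoxybenzyl]zinc chloride (LiCl complex in THF) | COc1cc(C[Zn]Cl)cc(OCc2ccccc2)c1OCc1ccccc1 | intermediate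
14 | (5R)-3-[3,4-bis(benzyloxy)-5-methoxybenzyl]-5-[(1R,2S,5R)-menthyloxy]furan-2(5H)-one | COc1cc(CC2=C[C@H](O[C@@H]3C[C@H](C)CC[C@H]3C(C)C)OC2=O)cc(OCc2ccccc2)c1OCc1ccccc1 | intermediate
15 | homovanillic acid, 2-(4-hydroxy-3-methoxyphenyl)acetic acid | COc1cc(CC(=O)O)ccc1O | starting material
16 | 2-(4-benzyloxy-3-methoxyphenyl)acetic acid | COc1cc(CC(=O)O)ccc1OCc1ccccc1 | intermediate
17 | (3S,4R,5R)-3-[3,4-bis(benzyloxy)-5-methoxybenzyl]-4-(4-benzyloxy-3-methoxybenzyl)-5-[(1R,2S,5R)-menthyloxy]dihydrofuran-2(3H)-one | COc1cc(C[C@H]2[C@H](O[C@@H]3C[C@H](C)CC[C@H]3C(C)C)OC(=O)[C@H]2Cc2cc(OCc3ccccc3)c(OCc3ccccc3)c(OC)c2)ccc1OCc1ccccc1 | intermediate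
18 | (3R,4R,5R)-3-[3,4-bis(benzyloxy)-5-methoxybenzyl]-4-(4-benzyloxy-3-methoxybenzyl)-5-[(1R,2S,5R)-menthyloxy]dihydrofuran-2(3H)-one | COc1cc(C[C@H]2[C@H](O[C@@H]3C[C@H](C)CC[C@H]3C(C)C)OC(=O)[C@@H]2Cc2cc(OCc3ccccc3)c(OCc3ccccc3)c(OC)c2)ccc1OCc1ccccc1 | intermediate
19 | (2R,3R)-2-[3,4-bis(benzyloxy)-5-methoxybenzyl]-3-(4-benzyloxy-3-methoxybenzyl)-4-oxobutanoic acid (potassium salt in the flask) | COc1cc(C[C@@H](C=O)[C@@H](Cc2cc(OCc3ccccc3)c(OCc3ccccc3)c(OC)c2)C(=O)O)ccc1OCc1ccccc1 | intermediate
20 | (2R,3R)-2-[3,4-bis(benzyloxy)-5-methoxybenzyl]-3-(4-benzyloxy-3-methoxybenzyl)-4-hydroxybutanoic acid (potassium salt in the flask) | COc1cc(C[C@@H](CO)[C@@H](Cc2cc(OCc3ccccc3)c(OCc3ccccc3)c(OC)c2)C(=O)O)ccc1OCc1ccccc1 | intermediate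
21 | (3R,4R)-3-[3,4-bis(benzyloxy)-5-methoxybenzyl]-4-(4-benzyloxy-3-methoxybenzyl)dihydrofuran-2(3H)-one | COc1cc(C[C@H]2COC(=O)[C@@H]2Cc2cc(OCc3ccccc3)c(OCc3ccccc3)c(OC)c2)ccc1OCc1ccccc1 | intermediate
22 | (−)-thujaplicatin, (3R,4R)-3-(3,4-dihydroxy-5-methoxybenzyl)-4-(4-hydroxy-3-methoxybenzyl)dihydrofuran-2(3H)-one | COc1cc(C[C@H]2COC(=O)[C@@H]2Cc2cc(O)c(O)c(OC)c2)ccc1O | target

## Step count and risks

Total: 11 steps. Longest linear sequence: 7 steps (1, 2, 3, 7, 9, 10, 11 from furfural; the arm from 5-hydroxyvanillin through steps 4, 5, 6, 7, 9, 10, 11 is equally long).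

Step 9 (key step). The stabilised benzyl radical may add too slowly to the trisubstituted acceptor, so that radical dimerisation and stalled catalyst turnover take over. The C5 configuration of 14 may erode through γ-deprotonation before the addition. Equilibration at C3 may stay incomplete. The fallback is anionic and sets out from 6 and 12, returning at 18. 2-(4-Benzyloxy-3-methoxyphenyl)-1,3-dithiane F1, made from commercial 4-benzyloxy-3-methoxybenzaldehyde and propane-1,3-dithiol with BF3·OEt2, is lithiated with n-BuLi at −78 °C and added to 6, where it should enter trans to the menthyloxy group. The lactone enolate is trapped in the same flask with 12 (NaI, DMPU) trans to the new C4 substituent, giving (3R,4R,5R)-3-[3,4-bis(benzyloxy)-5-methoxybenzyl]-4-[2-(4-benzyloxy-3-methoxyphenyl)-1,3-dithian-2-yl]-5-menthyloxydihydrofuran-2(3H)-one F2. Desulfurisation with NiCl2·6H2O and NaBH4 turns the dithiane carbon into the benzylic CH2 and should give 18 with C3 already trans.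

Step 7. Zinc insertion into the electron-rich benzylic chloride may be accompanied by Wurtz-type homocoupling, and the bromobutenolide may be reduced or degraded at palladium (ionisation of the allylic acyl acetal) instead of coupling. The fallback reverses the order in which the arms are attached; it sets out from 6 and 16 and returns at 18. The decarboxylative radical addition of 16 is run on the unsubstituted butenolide 6 under the conditions of step 9 without DBU, to give (4R,5R)-4-(4-benzyloxy-3-methoxybenzyl)-5-menthyloxydihydrofuran-2(3H)-one F3. Its lithium enolate (LDA, THF, −78 °C) is alkylated with 12 (NaI, DMPU) on the face away from the C4 arm, which should give 18.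

Step 10. The transient aldehyde 19 may enolise in hydroxide before it is reduced, which would epimerise C4. The fallback separates the two events and avoids hydroxide; it sets out from 18 and returns at 21. Aqueous acid (TFA–H2O–THF, 25 °C) cleaves the acetal to the lactol (3R,4R)-3-[3,4-bis(benzyloxy)-5-methoxybenzyl]-4-(4-benzyloxy-3-methoxybenzyl)-5-hydroxydihydrofuran-2(3H)-one F4 with release of menthol. NaBH4 in EtOH at 0 °C reduces the lactol through its open form, and dilute HCl closes the lactone to 21.

Step 3. The amine may partly epimerise C5 through the aromatic 2-oxidofuran, and bromine or adventitious HBr may cleave the acetal. The fallback brings the bromine in with the furan, so the chiral acetal never meets bromine or base; it sets out from 4 and commercial 3-bromofuran-2-carbaldehyde and returns at 8. Photooxygenation as in step 1 should give 3-bromo-5-hydroxyfuran-2(5H)-one F5. Acetalisation with 4 as in step 2 gives 8 together with (5S)-3-bromo-5-menthyloxyfuran-2(5H)-one F6. The two are separated by crystallisation or chromatography, and F6 is re-equilibrated with acid.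

## Further compounds

F1 | step 9 | 2-(4-benzyloxy-3-methoxyphenyl)-1,3-dithiane | COc1cc(C2SCCCS2)ccc1OCc1ccccc1
F2 | step 9 | (3R,4R,5R)-3-[3,4-bis(benzyloxy)-5-methoxybenzyl]-4-[2-(4-benzyloxy-3-methoxyphenyl)-1,3-dithian-2-yl]-5-[(1R,2S,5R)-menthyloxy]dihydrofuran-2(3H)-one | COc1cc(C2([C@H]3[C@H](O[C@@H]4C[C@H](C)CC[C@H]4C(C)C)OC(=O)[C@@H]3Cc3cc(OCc4ccccc4)c(OCc4ccccc4)c(OC)c3)SCCCS2)ccc1OCc1ccccc1
F3 | step 7 | (4R,5R)-4-(4-benzyloxy-3-methoxybenzyl)-5-[(1R,2S,5R)-menthyloxy]dihydrofuran-2(3H)-one | COc1cc(C[C@H]2[C@H](O[C@@H]3C[C@H](C)CC[C@H]3C(C)C)OC(=O)C2)ccc1OCc1ccccc1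
F4 | step 10 | (3R,4R)-3-[3,4-bis(benzyloxy)-5-methoxybenzyl]-4-(4-benzyloxy-3-methoxybenzyl)-5-hydroxydihydrofuran-2(3H)-one (mixture of C5 anomers) | COc1cc(C[C@H]2C(O)OC(=O)[C@@H]2Cc2cc(OCc3ccccc3)c(OCc3ccccc3)c(OC)c2)ccc1OCc1ccccc1
F5 | step 3 | 3-bromo-5-hydroxyfuran-2(5H)-one (racemic) | O=C1C(Br)=CC(O)O1
F6 | step 3 | (5S)-3-bromo-5-[(1R,2S,5R)-menthyloxy]furan-2(5H)-one | O=C1C(Br)=C[C@@H](O[C@@H]2C[C@H](C)CC[C@H]2C(C)C)O1
A1 | alternative 1 | (R)-2-(4-benzyloxy-3-methoxybenzyl)-4-[3,4-bis(benzyloxy)-5-methoxyphenyl]but-3-yn-1-ol | OC[C@H](Cc1ccc(OCc2ccccc2)c(OC)c1)C#Cc1cc(OCc2ccccc2)c(OCc2ccccc2)c(OC)c1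
A2 | alternative 1 | (R,E)-3-[3,4-bis(benzyloxy)-5-methoxybenzylidene]-4-(4-benzyloxy-3-methoxybenzyl)dihydrofuran-2(3H)-one | COc1cc(C[C@H]2COC(=O)/C2=C/c2cc(OCc3ccccc3)c(OCc3ccccc3)c(OC)c2)ccc1OCc1ccccc1
A3 | alternative 2 | tributyl({[(1S,2Z)-1-[3,4-bis(benzyloxy)-5-methoxyphenyl]-4-(4-benzyloxy-3-methoxyphenyl)but-2-en-1-yl]oxy}methyl)stannane | CCCC[Sn](CCCC)(CCCC)CO[C@@H](/C=C\Cc1ccc(OCc2ccccc2)c(OC)c1)c1cc(OCc2ccccc2)c(OCc2ccccc2)c(OC)c1
A4 | alternative 2 | (R,E)-2-(4-benzyloxy-3-methoxybenzyl)-4-[3,4-bis(benzyloxy)-5-methoxyphenyl]but-3-en-1-ol | OC[C@H](Cc1ccc(OCc2ccccc2)c(OC)c1)/C=C/c1cc(OCc2ccccc2)c(OCc2ccccc2)c(OC)c1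
A5 | alternative 3 | (R)-4-(4-benzyloxy-3-methoxybenzyl)-3-methylenedihydrofuran-2(3H)-one | COc1cc(C[C@H]2COC(=O)C2=C)ccc1OCc1ccccc1
A6 | alternative 3 | [3,4-bis(benzyloxy)-5-methoxyphenyl]boronic acid | COc1cc(B(O)O)cc(OCc2ccccc2)c1OCc1ccccc1
A7 | alternative 3 | (3R,4R)-3-[3,4-bis(benzyloxy)-5-methoxybenzyl]-4-(4-benzyloxy-3-methoxybenzyl)dihydrofuran-2(3H)-one (identical with 21) | COc1cc(C[C@H]2COC(=O)[C@@H]2Cc2cc(OCc3ccccc3)c(OCc3ccccc3)c(OC)c2)ccc1OCc1ccccc1
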